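**Retrosynthetic overview**

1. The plan rests on ring B, the benzene C3a–C4–C5–C6–C7–C7a fused to the dihydrofuran through O1–C7a and C3–C3a, with OMe on C7 and the CH2 arm on C5. It is made from a methyl 6-alkoxy-5-methoxypyridazine-3-carboxylate whose alkoxy group carries a terminal alkyne, by intramolecular [4+2] addition and loss of N2 (new bonds C3a–C7a and C4–C5; dihydrofuran ring and ring B closed together).
2. The cycloaddition precursor comes from an SNAr reaction between an anti homopropargylic alcohol (C2 and C3 set by allenylzinc addition to O-benzylvanillin) and a 6-chloropyridazine ester made from an aminochloropyridazine, so that every substitution site is unambiguous.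
3. The C5 ester becomes a benzylic bromide, which alkylates a succinate imide (Evans auxiliary); reduction and lactonisation give the (R)-β-substituted butyrolactone.
4. The open unit (C7', C8', ring A) is made separately by an anti-aldol reaction of a ring A arylacetyl imide with O-benzylvanillin and is attached as a benzylic bromide by trans α-alkylation of the lactone; desilylation and hydrogenolysis finish the synthesis.
5. Order of ring formation: dihydrofuran ring and ring B together (step 8), then the lactone (step 14); ring A, both guaiacyl rings and the pyridazine are bought as rings.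

Key step: step 8

Remark: the sense of induction in steps 4, 6, 12 and 19 is assigned from the accepted models (Kazlauskas rule; anti SN2' then syn SE2'; chelated Z-enolates attacked anti to the auxiliary benzyl group), and should one prove opposite, the acetate fraction or the enantiomeric auxiliary would be used.

Locants and short forms: O1, C2, C3, C3a–C7a are dihydrobenzofuran positions; C7' and C8' are the carbinol carbon and the aryl-bearing carbon of the open unit; ArB = (2S,3R)-2-(4-benzyloxy-3-methoxyphenyl)-7-methoxy-3-(triisopropylsilyloxymethyl)-2,3-dihydrobenzofuran-5-yl; ArA = 4-benzyloxy-3-[(1S,2S)-1-(4-benzyloxy-3-methoxyphenyl)-1,3-bis(tert-butyldimethylsilyloxy)propan-2-yl]-5-methoxyphenyl.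

**Route**

Step 1
Reactants: 1 6-chloro-4-methoxypyridazin-3-amine
Product: 2 methyl 6-amino-5-methoxypyridazine-3-carboxylate
Conditions: Pd(dppf)Cl2 (5 mol%), CO (10 bar), Et3N, MeOH, 100 °C
Reagents that add atoms: carbon monoxide [C-]#[O+]; methanol CO
Why: Palladium-catalysed methoxycarbonylation (oxidative addition of zerovalent palladium into the only C–Cl bond, CO insertion, methanolysis) should give the ester para to the amino-bearing carbon, and because the starting pyridazine carries one halogen and one amino group the positions of the ester and of the later leaving group are fixed without any regiochemical choice.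

Step 2
Reactants: 2 methyl 6-amino-5-methoxypyridazine-3-carboxylate
Product: 4 methyl 6-chloro-5-methoxypyridazine-3-carboxylate, via pyridazinediazonium chloride 3 (not isolated)
Conditions: t-BuONO, CuCl2, MeCN, 0 → 60 °C
Reagents that add atoms: copper dichloride Cl[Cu]Cl
Why: A Sandmeyer-type chlorodediazoniation under anhydrous conditions (diazotisation by the alkyl nitrite, chloride transfer from CuCl2) should replace the amino group by chlorine without the hydrolysis to a pyridazinone that aqueous diazotisation of an amine next to a ring nitrogen would cause.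

Step 3
Reactants: 5 but-3-yne-1,2-diol (racemic)
Product: 6 rac-1-(triisopropylsilyloxy)but-3-yn-2-ol
Conditions: i-Pr3SiCl (1.05 equiv), imidazole, CH2Cl2, 0 °C → rt
Reagents that add atoms: chlorotriisopropylsilane CC(C)[Si](Cl)(C(C)C)C(C)C
Why: Silylation with the bulky chlorosilane is selective for the primary hydroxyl, and the triisopropylsilyl group is chosen because it resists 1,3-migration to a neighbouring alkoxide in step 7 and survives the thermolysis.

Step 4
Reactants: 6 rac-1-(triisopropylsilyloxy)but-3-yn-2-ol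
Product: 7 (S)-1-(triisopropylsilyloxy)but-3-yn-2-ol
Conditions: immobilised Candida antarctica lipase B, vinyl acetate, hexane, 30 °C, run past half conversion
Reagents that add atoms: none
Why: Lipase-catalysed kinetic resolution by acyl transfer should, following the Kazlauskas rule (large CH2OSi group, small ethynyl group), acetylate the R alcohol and leave the S alcohol, whose enantiopurity is secured by running past half conversion.

Step 5
Reactants: 7 (S)-1-(triisopropylsilyloxy)but-3-yn-2-ol
Product: 8 (S)-1-(triisopropylsilyloxy)but-3-yn-2-yl methanesulfonate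
Conditions: MsCl, Et3N, CH2Cl2, −78 → 0 °C
Reagents that add atoms: methanesulfonyl chloride CS(=O)(=O)Cl
Why: Mesylation at low temperature forms the sulfonate at oxygen without touching the C–O bond, so the S configuration is kept and the labile propargylic mesylate is used directly.

Step 6
Reactants: 8 (S)-1-(triisopropylsilyloxy)but-3-yn-2-yl methanesulfonate; 9 4-(benzyloxy)-3-methoxybenzaldehyde (O-benzylvanillin)
Product: 11 (1S,2R)-1-(4-benzyloxy-3-methoxyphenyl)-2-(triisopropylsilyloxymethyl)but-3-yn-1-ol, via allenylzinc mesylate 10 (not isolated)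
Conditions: Pd(OAc)2 (5 mol%), PPh3 (5 mol%), Et2Zn (3 equiv), THF, −78 → −20 °C
Reagents that add atoms: none
Why: In this Marshall–Tamaru propargylation zerovalent palladium displaces the mesylate anti (SN2') to an allenylpalladium species that Et2Zn converts into allenylzinc 10, which adds syn (SE2') to the aldehyde through a six-membered chair-like transition state, so that C2 arises R by net inversion of the mesylate carbon and C1 arises S because the aryl group sits anti to the allenyl substituent (anti adduct, any syn isomer being removed by chromatography).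

Step 7
Reactants: 11 (1S,2R)-1-(4-benzyloxy-3-methoxyphenyl)-2-(triisopropylsilyloxymethyl)but-3-yn-1-ol; 4 methyl 6-chloro-5-methoxypyridazine-3-carboxylate
Product: 13 methyl 6-[(1S,2R)-1-(4-benzyloxy-3-methoxyphenyl)-2-(triisopropylsilyloxymethyl)but-3-ynyloxy]-5-methoxypyridazine-3-carboxylate, via sodium alkoxide 12 (not isolated)
Conditions: NaH (1.0 equiv), THF, 0 °C; then 4 (1.2 equiv), −20 → 0 °C
Reagents that add atoms: none
Why: Nucleophilic aromatic substitution by the alkoxide should take place at C6, the only halogen-bearing carbon, which is activated by both ring nitrogens and by the para ester, while the low temperature and the limiting amount of alkoxide keep attack at the ester carbonyl behind, and the carbinol configuration is retained because its C–O bond is not broken.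

Step 8
Reactants: 13 methyl 6-[(1S,2R)-1-(4-benzyloxy-3-methoxyphenyl)-2-(triisopropylsilyloxymethyl)but-3-ynyloxy]-5-methoxypyridazine-3-carboxylate
Product: 15 methyl (2S,3R)-2-(4-benzyloxy-3-methoxyphenyl)-7-methoxy-3-(triisopropylsilyloxymethyl)-2,3-dihydrobenzofuran-5-carboxylate, via bridged diaza adduct 14 (not isolated)
Conditions: 1,3,5-triisopropylbenzene (0.01 M), BHT (cat.), Ar, 210 °C, sealed tube
Reagents that add atoms: none
Why: The ester-bearing pyridazine acts as an electron-poor 2,3-diazadiene whose C6 and C3 add across the tethered alkyne in an intramolecular inverse-electron-demand [4+2] cycloaddition to give the 2,3-diazabicyclo[2.2.2]octatriene 14, which at once loses N2 by retro-[4+2] to leave benzene ring B. The closest known reaction type is the thermal intramolecular Diels–Alder reaction of 3-(but-3-ynyloxy)pyridazines to 2,3-dihydrobenzofurans. The dihydrofuran closes as a fused five-membered ring in the cycloaddition itself, because the three-atom tether O1–C2–C3 lets only the inner alkyne carbon reach the oxygen-bearing C6 (bond C3a–C7a), and ring B closes by the second new bond from the terminal alkyne carbon to the ester-bearing carbon (bond C4–C5) and becomes aromatic on extrusion of N2. No stereocentre is formed, since the bridgehead centres of 14 vanish on aromatisation and C2 and C3, set in step 6, carry no acidic hydrogen under neutral thermolysis. The step needs regioselectivity, which the tether enforces, and a cycloaddition rate above that of thermal ionisation or elimination of the benzylic heteroaryl ether: the ester lowers the diene LUMO against the two alkoxy donors, the trans-disubstituted short tether favours the folded rotamer, and high dilution in an apolar solvent suppresses bimolecular and ionic paths.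

Step 9
Reactants: 15 methyl (2S,3R)-2-(4-benzyloxy-3-methoxyphenyl)-7-methoxy-3-(triisopropylsilyloxymethyl)-2,3-dihydrobenzofuran-5-carboxylate
Product: 16 [(2S,3R)-2-(4-benzyloxy-3-methoxyphenyl)-7-methoxy-3-(triisopropylsilyloxymethyl)-2,3-dihydrobenzofuran-5-yl]methanol
Conditions: i-Bu2AlH (2.5 equiv), CH2Cl2, −78 → 0 °C; aq. potassium sodium tartrate
Reagents that add atoms: none
Why: i-Bu2AlH reduces the aryl ester to the benzylic alcohol at low temperature and leaves the silyl ether, the benzyl ether and the cyclic benzylic ether untouched.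

Step 10
Reactants: 16 [(2S,3R)-2-(4-benzyloxy-3-methoxyphenyl)-7-methoxy-3-(triisopropylsilyloxymethyl)-2,3-dihydrobenzofuran-5-yl]methanol
Product: 17 (2S,3R)-5-(bromomethyl)-2-(4-benzyloxy-3-methoxyphenyl)-7-methoxy-3-(triisopropylsilyloxymethyl)-2,3-dihydrobenzofuran
Conditions: CBr4, PPh3, 2,6-lutidine, CH2Cl2, 0 °C
Reagents that add atoms: carbon tetrabromide BrC(Br)(Br)Br
Why: The Appel reaction converts the primary benzylic alcohol into the bromide by SN2 attack of bromide on the alkoxyphosphonium ion, the lutidine buffer keeping the medium free of acid that could ionise the C2–O1 bond.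

Step 11
Reactants: 18 4-tert-butoxy-4-oxobutanoic acid; 19 (R)-4-benzyl-1,3-oxazolidin-2-one
Product: 21 tert-butyl 4-[(4R)-4-benzyl-2-oxo-1,3-oxazolidin-3-yl]-4-oxobutanoate, via mixed pivalic anhydride 20 (not isolated)
Conditions: t-BuCOCl, Et3N, THF, −20 °C; then 19, LiCl, rt
Reagents that add atoms: none
Why: N-Acylation of the oxazolidinone through the mixed pivalic anhydride (LiCl and Et3N as mild activators) is the standard entry to Evans imides, the nucleophile attacking the less hindered succinyl carbonyl.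

Step 12
Reactants: 21 tert-butyl 4-[(4R)-4-benzyl-2-oxo-1,3-oxazolidin-3-yl]-4-oxobutanoate; 17 (2S,3R)-5-(bromomethyl)-2-(4-benzyloxy-3-methoxyphenyl)-7-methoxy-3-(triisopropylsilyloxymethyl)-2,3-dihydrobenzofuran
Product: 23 tert-butyl (3R)-4-[(4R)-4-benzyl-2-oxo-1,3-oxazolidin-3-yl]-3-(ArB-methyl)-4-oxobutanoate, via sodium enolate 22 (not isolated)
Conditions: NaN(SiMe3)2, THF, −78 °C; then 17, −78 → −40 °C
Reagents that add atoms: none
Why: In this Evans alkylation the chelated sodium Z-enolate 22, formed at the more acidic imide α-CH2 and not at the ester α-CH2, is alkylated by the benzylic bromide on the face opposite to the benzyl group of the R auxiliary, which should set the new centre R.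

Step 13
Reactants: 23 tert-butyl (3R)-4-[(4R)-4-benzyl-2-oxo-1,3-oxazolidin-3-yl]-3-(ArB-methyl)-4-oxobutanoate
Product: 24 tert-butyl (3R)-3-(ArB-methyl)-4-hydroxybutanoate
Conditions: LiBH4, MeOH (1 equiv), THF, 0 °C
Reagents that add atoms: none
Why: LiBH4 reduces the exocyclic imide carbonyl, activated by lithium chelation, to the primary alcohol with release of the auxiliary, while the tert-butyl ester is too hindered to react at 0 °C and the new stereocentre is not enolisable in the product.

Step 14
Reactants: 24 tert-butyl (3R)-3-(ArB-methyl)-4-hydroxybutanoate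
Product: 25 (4R)-4-(ArB-methyl)oxolan-2-one
Conditions: TsOH·H2O (10 mol%), toluene, 60 °C
Reagents that add atoms: none
Why: Acid-catalysed lactonisation (intramolecular acyl substitution with loss of tert-butanol, a 5-exo-trig closure) forms the butyrolactone, and catalytic sulfonic acid in an apolar solvent is mild enough for the triisopropylsilyl ether and the cyclic benzylic ether.

Step 15
Reactants: 26 methyl 3-bromo-4-hydroxy-5-methoxybenzoate
Product: 27 methyl 4-(benzyloxy)-3-bromo-5-methoxybenzoate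
Conditions: BnBr, K2CO3, DMF, rt
Reagents that add atoms: benzyl bromide BrCc1ccccc1
Why: Williamson etherification of the phenoxide with benzyl bromide protects the ring A phenol as the ether that is removed in the last step.

Step 16
Reactants: 27 methyl 4-(benzyloxy)-3-bromo-5-methoxybenzoate
Product: 28 methyl 4-(benzyloxy)-3-(2-tert-butoxy-2-oxoethyl)-5-methoxybenzoate
Conditions: BrZnCH2CO2t-Bu, Pd2(dba)3 (2 mol%), XPhos (8 mol%), THF, 65 °C
Reagents that add atoms: (2-tert-butoxy-2-oxoethyl)zinc bromide CC(C)(C)OC(=O)C[Zn]Br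
Why: Negishi-type cross-coupling of the Reformatsky reagent (palladium-catalysed α-arylation of a zinc ester enolate) places the acetic ester arm on the bromide carbon ortho to the benzyloxy group, and the mild zinc enolate tolerates the methyl benzoate.

Step 17
Reactants: 28 methyl 4-(benzyloxy)-3-(2-tert-butoxy-2-oxoethyl)-5-methoxybenzoate
Product: 29 2-[2-(benzyloxy)-3-methoxy-5-(methoxycarbonyl)phenyl]acetic acid
Conditions: CF3CO2H/CH2Cl2 (1:4), 0 °C → rt
Reagents that add atoms: none
Why: Acidolysis of the tert-butyl ester by loss of 2-methylpropene frees the arylacetic acid, whereas the methyl benzoate and, at short exposure at low temperature, the aryl benzyl ether survive.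

Step 18
Reactants: 29 2-[2-(benzyloxy)-3-methoxy-5-(methoxycarbonyl)phenyl]acetic acid; 30 (S)-4-benzyl-1,3-oxazolidin-2-one
Product: 32 methyl 3-{2-[(4S)-4-benzyl-2-oxo-1,3-oxazolidin-3-yl]-2-oxoethyl}-4-(benzyloxy)-5-methoxybenzoate, via mixed pivalic anhydride 31 (not isolated)
Conditions: t-BuCOCl, Et3N, THF, −20 °C; then 30, LiCl, rt
Reagents that add atoms: none
Why: The mixed pivalic anhydride acylates the S oxazolidinone as in step 11, giving the imide that carries the ring A aryl group on the future C8'.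

Step 19
Reactants: 32 methyl 3-{2-[(4S)-4-benzyl-2-oxo-1,3-oxazolidin-3-yl]-2-oxoethyl}-4-(benzyloxy)-5-methoxybenzoate; 9 4-(benzyloxy)-3-methoxybenzaldehyde
Product: 34 methyl 3-[(2R,3S)-1-[(4S)-4-benzyl-2-oxo-1,3-oxazolidin-3-yl]-3-(4-benzyloxy-3-methoxyphenyl)-3-hydroxy-1-oxopropan-2-yl]-4-(benzyloxy)-5-methoxybenzoate, via trimethylsilyl ether 33 (not isolated)
Conditions: MgCl2 (20 mol%), Et3N, Me3SiCl, EtOAc, rt; then aq. citric acid, THF, 0 °C
Reagents that add atoms: none
Why: In this Evans magnesium halide-catalysed anti-aldol reaction Et3N and MgCl2 generate the chelated Z magnesium enolate, which should add to the aromatic aldehyde through a boat-like transition state on the face anti to the auxiliary benzyl group, so that the auxiliary sets the aryl-bearing carbon (R in 34, S at C8' after reduction) and the anti mode sets the carbinol carbon C7' (S), while silylation of the aldolate by Me3SiCl drives turnover and blocks retro-aldol cleavage.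

Step 20
Reactants: 34 methyl 3-[(2R,3S)-1-[(4S)-4-benzyl-2-oxo-1,3-oxazolidin-3-yl]-3-(4-benzyloxy-3-methoxyphenyl)-3-hydroxy-1-oxopropan-2-yl]-4-(benzyloxy)-5-methoxybenzoate
Product: 35 methyl 4-(benzyloxy)-3-[(1S,2S)-1-(4-benzyloxy-3-methoxyphenyl)-1,3-dihydroxypropan-2-yl]-5-methoxybenzoate
Conditions: NaBH4, THF/H2O (4:1), 0 °C → rt
Reagents that add atoms: none
Why: NaBH4 in wet THF reduces the imide carbonyl to the primary alcohol with release of the auxiliary under nearly neutral conditions that should spare the methyl benzoate and avoid retro-aldol cleavage or epimerisation at the aryl-bearing carbon.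

Step 21
Reactants: 35 methyl 4-(benzyloxy)-3-[(1S,2S)-1-(4-benzyloxy-3-methoxyphenyl)-1,3-dihydroxypropan-2-yl]-5-methoxybenzoate
Product: 36 methyl 4-(benzyloxy)-3-[(1S,2S)-1-(4-benzyloxy-3-methoxyphenyl)-1,3-bis(tert-butyldimethylsilyloxy)propan-2-yl]-5-methoxybenzoate
Conditions: t-BuMe2SiOTf (2.5 equiv), 2,6-lutidine, CH2Cl2, −78 → 0 °C
Reagents that add atoms: tert-butyldimethylsilyl trifluoromethanesulfonate CC(C)(C)[Si](C)(C)OS(=O)(=O)C(F)(F)F
Why: Silylation of both hydroxyls with the silyl triflate and a hindered base gives ethers that withstand hydride, phosphine and amide base and that fluoride removes at the end without ionising the electron-rich benzylic C7'–O bond.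

Step 22
Reactants: 36 methyl 4-(benzyloxy)-3-[(1S,2S)-1-(4-benzyloxy-3-methoxyphenyl)-1,3-bis(tert-butyldimethylsilyloxy)propan-2-yl]-5-methoxybenzoate
Product: 37 ArA-methanol, {4-(benzyloxy)-3-[(1S,2S)-1-(4-benzyloxy-3-methoxyphenyl)-1,3-bis(tert-butyldimethylsilyloxy)propan-2-yl]-5-methoxyphenyl}methanol
Conditions: i-Bu2AlH (2.5 equiv), CH2Cl2, −78 → 0 °C; aq. potassium sodium tartrate
Reagents that add atoms: none
Why: i-Bu2AlH reduces the methyl benzoate to the benzylic alcohol and does not touch silyl or benzyl ethers.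

Step 23
Reactants: 37 ArA-methanol
Product: 38 ArA-methyl bromide, 2-(benzyloxy)-5-(bromomethyl)-1-[(1S,2S)-1-(4-benzyloxy-3-methoxyphenyl)-1,3-bis(tert-butyldimethylsilyloxy)propan-2-yl]-3-methoxybenzene
Conditions: CBr4, PPh3, 2,6-lutidine, CH2Cl2, 0 °C
Reagents that add atoms: carbon tetrabromide BrC(Br)(Br)Br
Why: The Appel reaction under lutidine buffering gives the electron-rich benzylic bromide, which is used at once, without acid-induced loss of the benzylic silyl ether.

Step 24
Reactants: 25 (4R)-4-(ArB-methyl)oxolan-2-one; 38 ArA-methyl bromide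
Product: 40 (3R,4R)-3-(ArA-methyl)-4-(ArB-methyl)oxolan-2-one, via lithium enolate 39 (not isolated)
Conditions: LiN(SiMe3)2, THF, −78 °C; then 38, DMPU, −78 → −40 °C
Reagents that add atoms: none
Why: Alkylation of the lithium enolate of the 4-substituted butyrolactone by the benzylic bromide takes place on the face anti to the C4 substituent, which should set C3 as R and give the trans-3,4-disubstituted lactone, the thermodynamically preferred isomer as well.

Step 25
Reactants: 40 (3R,4R)-3-(ArA-methyl)-4-(ArB-methyl)oxolan-2-one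
Product: 41 (3R,4R)-3-{[4-(benzyloxy)-3-[(1S,2S)-1-(4-benzyloxy-3-methoxyphenyl)-1,3-dihydroxypropan-2-yl]-5-methoxyphenyl]methyl}-4-{[(2S,3R)-2-(4-benzyloxy-3-methoxyphenyl)-3-(hydroxymethyl)-7-methoxy-2,3-dihydrobenzofuran-5-yl]methyl}oxolan-2-one
Conditions: Bu4NF, AcOH, THF, rt → 40 °C
Reagents that add atoms: none
Why: Fluoride cleaves the triisopropylsilyl and both tert-butyldimethylsilyl ethers through strong Si–F bond formation, and the acetic acid buffer keeps the alkoxides protonated so that the lactone, C3 and the benzylic carbinol are not disturbed.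

Step 26
Reactants: 41 the tris(benzyl ether) triol of step 25
Product: 42 (3R,4R)-3-{[3-[(1S,2S)-1,3-dihydroxy-1-(4-hydroxy-3-methoxyphenyl)propan-2-yl]-4-hydroxy-5-methoxyphenyl]methyl}-4-{[(2S,3R)-2-(4-hydroxy-3-methoxyphenyl)-3-(hydroxymethyl)-7-methoxy-2,3-dihydrobenzofuran-5-yl]methyl}oxolan-2-one (CNP0186558.2)
Conditions: H2 (1 atm), palladium on carbon (10% Pd/C), EtOAc/EtOH, rt
Reagents that add atoms: none
Why: Hydrogenolysis of the three aryl benzyl ethers over palladium on carbon in a neutral solvent at atmospheric pressure is faster than cleavage of the cyclic benzylic ether O1–C2 or of the benzylic C7'–OH bond, so stopping at the uptake of three equivalents of H2 should give the target.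

**Compound list**

1 | 6-chloro-4-methoxypyridazin-3-amine | COc1cc(Cl)nnc1N | starting material
2 | methyl 6-amino-5-methoxypyridazine-3-carboxylate | COC(=O)c1cc(OC)c(N)nn1 | intermediate
3 | 4-methoxy-6-(methoxycarbonyl)pyridazine-3-diazonium chloride | COC(=O)c1cc(OC)c([N+]#N)nn1.[Cl-] | intermediate
4 | methyl 6-chloro-5-methoxypyridazine-3-carboxylate | COC(=O)c1cc(OC)c(Cl)nn1 | intermediate
5 | but-3-yne-1,2-diol (racemic) | C#CC(O)CO | starting material
6 | rac-1-(triisopropylsilyloxy)but-3-yn-2-ol | C#CC(O)CO[Si](C(C)C)(C(C)C)C(C)C | intermediate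
7 | (S)-1-(triisopropylsilyloxy)but-3-yn-2-ol | C#C[C@H](O)CO[Si](C(C)C)(C(C)C)C(C)C | intermediate
8 | (S)-1-(triisopropylsilyloxy)but-3-yn-2-yl methanesulfonate | C#C[C@H](OS(C)(=O)=O)CO[Si](C(C)C)(C(C)C)C(C)C | intermediate
9 | 4-(benzyloxy)-3-methoxybenzaldehyde (O-benzylvanillin) | COc1cc(C=O)ccc1OCc1ccccc1 | starting material
10 | (aS)-[4-(triisopropylsilyloxy)buta-1,2-dien-1-yl]zinc methanesulfonate | [H]C(CO[Si](C(C)C)(C(C)C)C(C)C)=[C@]=C([H])[Zn]OS(C)(=O)=O | intermediate
11 | (1S,2R)-1-(4-benzyloxy-3-methoxyphenyl)-2-(triisopropylsilyloxymethyl)but-3-yn-1-ol | O[C@H](c1ccc(OCc2ccccc2)c(OC)c1)[C@@H](CO[Si](C(C)C)(C(C)C)C(C)C)C#C | intermediate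
12 | sodium (1S,2R)-1-(4-benzyloxy-3-methoxyphenyl)-2-(triisopropylsilyloxymethyl)but-3-yn-1-olate | [Na+].[O-][C@H](c1ccc(OCc2ccccc2)c(OC)c1)[C@@H](CO[Si](C(C)C)(C(C)C)C(C)C)C#C | intermediate
13 | methyl 6-[(1S,2R)-1-(4-benzyloxy-3-methoxyphenyl)-2-(triisopropylsilyloxymethyl)but-3-ynyloxy]-5-methoxypyridazine-3-carboxylate | COC(=O)c1cc(OC)c(O[C@H](c2ccc(OCc3ccccc3)c(OC)c2)[C@@H](CO[Si](C(C)C)(C(C)C)C(C)C)C#C)nn1 | intermediate
14 | 2,3-diazabicyclo[2.2.2]octa-2,5,7-triene adduct of 13 (N=N bridge between the former pyridazine C3 and C6, dihydrofuran already fused; bridgehead configuration left open, both forms give 15) | COC(=O)C12N=NC3(O[C@H](c4ccc(OCc5ccccc5)c(OC)c4)[C@@H](CO[Si](C(C)C)(C(C)C)C(C)C)C3=C1)C(OC)=C2 | intermediate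
15 | methyl (2S,3R)-2-(4-benzyloxy-3-methoxyphenyl)-7-methoxy-3-(triisopropylsilyloxymethyl)-2,3-dihydrobenzofuran-5-carboxylate | COC(=O)c1cc(OC)c2c(c1)[C@H](CO[Si](C(C)C)(C(C)C)C(C)C)[C@@H](c1ccc(OCc3ccccc3)c(OC)c1)O2 | intermediate
16 | [(2S,3R)-2-(4-benzyloxy-3-methoxyphenyl)-7-methoxy-3-(triisopropylsilyloxymethyl)-2,3-dihydrobenzofuran-5-yl]methanol | OCc1cc(OC)c2c(c1)[C@H](CO[Si](C(C)C)(C(C)C)C(C)C)[C@@H](c1ccc(OCc3ccccc3)c(OC)c1)O2 | intermediate
17 | (2S,3R)-5-(bromomethyl)-2-(4-benzyloxy-3-methoxyphenyl)-7-methoxy-3-(triisopropylsilyloxymethyl)-2,3-dihydrobenzofuran | BrCc1cc(OC)c2c(c1)[C@H](CO[Si](C(C)C)(C(C)C)C(C)C)[C@@H](c1ccc(OCc3ccccc3)c(OC)c1)O2 | intermediate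
18 | 4-tert-butoxy-4-oxobutanoic acid | CC(C)(C)OC(=O)CCC(=O)O | starting material
19 | (R)-4-benzyl-1,3-oxazolidin-2-one | O=C1N[C@H](Cc2ccccc2)CO1 | starting material
20 | 4-tert-butoxy-4-oxobutanoic pivalic anhydride | CC(C)(C)OC(=O)CCC(=O)OC(=O)C(C)(C)C | intermediate
21 | tert-butyl 4-[(4R)-4-benzyl-2-oxo-1,3-oxazolidin-3-yl]-4-oxobutanoate | CC(C)(C)OC(=O)CCC(=O)N1[C@H](Cc2ccccc2)COC1=O | intermediate
22 | sodium Z-enolate of 21 | [Na+].CC(C)(C)OC(=O)C/C=C(\[O-])N1[C@H](Cc2ccccc2)COC1=O | intermediate
23 | tert-butyl (3R)-4-[(4R)-4-benzyl-2-oxo-1,3-oxazolidin-3-yl]-3-(ArB-methyl)-4-oxobutanoate | CC(C)(C)OC(=O)C[C@@H](Cc1cc(OC)c2c(c1)[C@H](CO[Si](C(C)C)(C(C)C)C(C)C)[C@@H](c1ccc(OCc3ccccc3)c(OC)c1)O2)C(=O)N1[C@H](Cc2ccccc2)COC1=O | intermediate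
24 | tert-butyl (3R)-3-(ArB-methyl)-4-hydroxybutanoate | CC(C)(C)OC(=O)C[C@@H](Cc1cc(OC)c2c(c1)[C@H](CO[Si](C(C)C)(C(C)C)C(C)C)[C@@H](c1ccc(OCc3ccccc3)c(OC)c1)O2)CO | intermediate
25 | (4R)-4-(ArB-methyl)oxolan-2-one | O=C1C[C@@H](Cc2cc(OC)c3c(c2)[C@H](CO[Si](C(C)C)(C(C)C)C(C)C)[C@@H](c2ccc(OCc4ccccc4)c(OC)c2)O3)CO1 | intermediate
26 | methyl 3-bromo-4-hydroxy-5-methoxybenzoate | COC(=O)c1cc(Br)c(O)c(OC)c1 | starting material
27 | methyl 4-(benzyloxy)-3-bromo-5-methoxybenzoate | COC(=O)c1cc(Br)c(OCc2ccccc2)c(OC)c1 | intermediate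
28 | methyl 4-(benzyloxy)-3-(2-tert-butoxy-2-oxoethyl)-5-methoxybenzoate | COC(=O)c1cc(CC(=O)OC(C)(C)C)c(OCc2ccccc2)c(OC)c1 | intermediate
29 | 2-[2-(benzyloxy)-3-methoxy-5-(methoxycarbonyl)phenyl]acetic acid | COC(=O)c1cc(CC(=O)O)c(OCc2ccccc2)c(OC)c1 | intermediate
30 | (S)-4-benzyl-1,3-oxazolidin-2-one | O=C1N[C@@H](Cc2ccccc2)CO1 | starting material
31 | 2-[2-(benzyloxy)-3-methoxy-5-(methoxycarbonyl)phenyl]acetic pivalic anhydride | COC(=O)c1cc(CC(=O)OC(=O)C(C)(C)C)c(OCc2ccccc2)c(OC)c1 | intermediate
32 | methyl 3-{2-[(4S)-4-benzyl-2-oxo-1,3-oxazolidin-3-yl]-2-oxoethyl}-4-(benzyloxy)-5-methoxybenzoate | COC(=O)c1cc(CC(=O)N2[C@@H](Cc3ccccc3)COC2=O)c(OCc2ccccc2)c(OC)c1 | intermediate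
33 | trimethylsilyl ether of 34 | COc1cc([C@@H](O[Si](C)(C)C)[C@H](C(=O)N2[C@@H](Cc3ccccc3)COC2=O)c2cc(C(=O)OC)cc(OC)c2OCc2ccccc2)ccc1OCc1ccccc1 | intermediate
34 | methyl 3-[(2R,3S)-1-[(4S)-4-benzyl-2-oxo-1,3-oxazolidin-3-yl]-3-(4-benzyloxy-3-methoxyphenyl)-3-hydroxy-1-oxopropan-2-yl]-4-(benzyloxy)-5-methoxybenzoate | COc1cc([C@@H](O)[C@H](C(=O)N2[C@@H](Cc3ccccc3)COC2=O)c2cc(C(=O)OC)cc(OC)c2OCc2ccccc2)ccc1OCc1ccccc1 | intermediate
35 | methyl 4-(benzyloxy)-3-[(1S,2S)-1-(4-benzyloxy-3-methoxyphenyl)-1,3-dihydroxypropan-2-yl]-5-methoxybenzoate | COc1cc([C@@H](O)[C@H](CO)c2cc(C(=O)OC)cc(OC)c2OCc2ccccc2)ccc1OCc1ccccc1 | intermediate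
36 | methyl 4-(benzyloxy)-3-[(1S,2S)-1-(4-benzyloxy-3-methoxyphenyl)-1,3-bis(tert-butyldimethylsilyloxy)propan-2-yl]-5-methoxybenzoate | COc1cc([C@@H](O[Si](C)(C)C(C)(C)C)[C@H](CO[Si](C)(C)C(C)(C)C)c2cc(C(=O)OC)cc(OC)c2OCc2ccccc2)ccc1OCc1ccccc1 | intermediate
37 | ArA-methanol | COc1cc([C@@H](O[Si](C)(C)C(C)(C)C)[C@H](CO[Si](C)(C)C(C)(C)C)c2cc(CO)cc(OC)c2OCc2ccccc2)ccc1OCc1ccccc1 | intermediate
38 | ArA-methyl bromide | COc1cc([C@@H](O[Si](C)(C)C(C)(C)C)[C@H](CO[Si](C)(C)C(C)(C)C)c2cc(CBr)cc(OC)c2OCc2ccccc2)ccc1OCc1ccccc1 | intermediate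
39 | lithium enolate of 25 | [Li+].[O-]C1=C[C@@H](Cc2cc(OC)c3c(c2)[C@H](CO[Si](C(C)C)(C(C)C)C(C)C)[C@@H](c2ccc(OCc4ccccc4)c(OC)c2)O3)CO1 | intermediate
40 | (3R,4R)-3-(ArA-methyl)-4-(ArB-methyl)oxolan-2-one | COc1cc([C@@H](O[Si](C)(C)C(C)(C)C)[C@H](CO[Si](C)(C)C(C)(C)C)c2cc(C[C@H]3C(=O)OC[C@@H]3Cc3cc(OC)c4c(c3)[C@H](CO[Si](C(C)C)(C(C)C)C(C)C)[C@@H](c3ccc(OCc5ccccc5)c(OC)c3)O4)cc(OC)c2OCc2ccccc2)ccc1OCc1ccccc1 | intermediate
41 | (3R,4R)-3-{[4-(benzyloxy)-3-[(1S,2S)-1-(4-benzyloxy-3-methoxyphenyl)-1,3-dihydroxypropan-2-yl]-5-methoxyphenyl]methyl}-4-{[(2S,3R)-2-(4-benzyloxy-3-methoxyphenyl)-3-(hydroxymethyl)-7-methoxy-2,3-dihydrobenzofuran-5-yl]methyl}oxolan-2-one | COc1cc([C@@H](O)[C@H](CO)c2cc(C[C@H]3C(=O)OC[C@@H]3Cc3cc(OC)c4c(c3)[C@H](CO)[C@@H](c3ccc(OCc5ccccc5)c(OC)c3)O4)cc(OC)c2OCc2ccccc2)ccc1OCc1ccccc1 | intermediate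
42 | (3R,4R)-3-{[3-[(1S,2S)-1,3-dihydroxy-1-(4-hydroxy-3-methoxyphenyl)propan-2-yl]-4-hydroxy-5-methoxyphenyl]methyl}-4-{[(2S,3R)-2-(4-hydroxy-3-methoxyphenyl)-3-(hydroxymethyl)-7-methoxy-2,3-dihydrobenzofuran-5-yl]methyl}oxolan-2-one (CNP0186558.2) | COc1cc([C@@H](O)[C@H](CO)c2cc(C[C@H]3C(=O)OC[C@@H]3Cc3cc(OC)c4c(c3)[C@H](CO)[C@@H](c3ccc(O)c(OC)c3)O4)cc(OC)c2O)ccc1O | target

**Step count**

Total: 26 steps. Longest linear sequence: 14 steps (from 5 through steps 3–10, 12–14 and 24–26).

**Steps most likely to fail, with fallbacks**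

Step 8. The cycloaddition may be outrun by thermal cleavage of the benzylic pyridazinyl ether (ionisation of the electron-rich benzylic C–O bond, or six-centre elimination to an enyne), because the two alkoxy donors raise the diene LUMO and force a high temperature. In the fallback ring B is bought and the dihydrofuran is closed by C–O bond formation; it sets out from imide 32 and aldehyde 9 and comes back at 15.
- A boron-mediated Evans syn-aldol reaction (Bu2BOTf, i-Pr2NEt, CH2Cl2, −78 → 0 °C) should give the syn adduct F1. The boron enolate reacts on the enolate face opposite to that used in step 19, so the aryl-bearing carbon has the configuration needed for C3.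
- NaBH4 in wet THF should give diol F2.
- Hydrogenolysis of both benzyl ethers (H2, palladium on carbon) should give bisphenol F3.
- Catalytic TsOH in CH2Cl2 should ionise the 4-hydroxybenzylic alcohol to a para-quinone methide that the ortho phenol traps, giving the thermodynamically preferred trans-dihydrobenzofuran F4, C2 being set trans to the C3 substituent.
- Selective benzylation of the phenol (BnBr, K2CO3, acetone) should give benzyl ether F5, and silylation of the primary alcohol (i-Pr3SiCl, imidazole) returns to 15.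

Step 19. Anti selectivity may erode, or the aryl-stabilised magnesium enolate may react sluggishly and the adduct may revert by retro-aldol cleavage before silylation. The fallback sets the same two centres by an anti-selective carbonyl allylation; it sets out from bromide 27 and aldehyde 9 and comes back at diol 35.
- Sonogashira coupling of 27 with propyne (Pd(PPh3)2Cl2, CuI, Et3N, DMF, 50 °C) should give aryl propyne F6.
- Ruthenium-catalysed alkyne-mediated (α-aryl)allylation of 9 under transfer hydrogenation conditions (Ru(O2CCF3)2(CO)(PPh3)2, a Josiphos ligand of the enantiomeric series that gives the 1S,2R product, 2-propanol as reductant, THF, 95 °C) should give the anti homoallylic alcohol F7. The alkyne isomerises to the aryl allene, hydrometalation gives an allylruthenium species, and this adds through a closed transition state.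
- Ozonolysis of the vinyl group with reductive work-up (O3, CH2Cl2/MeOH, −78 °C; NaBH4) returns to 35.

Step 7. The hindered secondary alkoxide may attack the electrophilic ester carbonyl in competition with the methoxy-flanked C6, giving ester exchange and releasing methoxide that then consumes 4. The fallback makes the ether before any ester is present; it sets out from 1 and alcohol 11 and comes back at 13.
- Fluorodediazoniation of 1 (NaNO2, HF·pyridine, 0 °C → rt) should give 6-chloro-3-fluoro-4-methoxypyridazine F8.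
- Alkoxide 12 (from 11 and NaH, THF, −40 °C) should displace fluoride, which leaves far faster than chloride in SNAr, to give the chloropyridazinyl ether F9.
- Methoxycarbonylation of the remaining C–Cl bond (Pd(dppf)Cl2, CO, Et3N, MeOH) gives 13, the methanol solvent under CO pressure intercepting the acylpalladium species ahead of the terminal alkyne.

Further compounds

F1 | step 8 | methyl 3-[(2S,3S)-1-[(4S)-4-benzyl-2-oxo-1,3-oxazolidin-3-yl]-3-(4-benzyloxy-3-methoxyphenyl)-3-hydroxy-1-oxopropan-2-yl]-4-(benzyloxy)-5-methoxybenzoate | COc1cc([C@@H](O)[C@@H](C(=O)N2[C@@H](Cc3ccccc3)COC2=O)c2cc(C(=O)OC)cc(OC)c2OCc2ccccc2)ccc1OCc1ccccc1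
F2 | step 8 | methyl 4-(benzyloxy)-3-[(1S,2R)-1-(4-benzyloxy-3-methoxyphenyl)-1,3-dihydroxypropan-2-yl]-5-methoxybenzoate | COc1cc([C@@H](O)[C@@H](CO)c2cc(C(=O)OC)cc(OC)c2OCc2ccccc2)ccc1OCc1ccccc1
F3 | step 8 | methyl 3-[(1S,2R)-1,3-dihydroxy-1-(4-hydroxy-3-methoxyphenyl)propan-2-yl]-4-hydroxy-5-methoxybenzoate | COc1cc([C@@H](O)[C@@H](CO)c2cc(C(=O)OC)cc(OC)c2O)ccc1O
F4 | step 8 | methyl (2S,3R)-2-(4-hydroxy-3-methoxyphenyl)-3-(hydroxymethyl)-7-methoxy-2,3-dihydrobenzofuran-5-carboxylate | COC(=O)c1cc(OC)c2c(c1)[C@H](CO)[C@@H](c1ccc(O)c(OC)c1)O2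
F5 | step 8 | methyl (2S,3R)-2-(4-benzyloxy-3-methoxyphenyl)-3-(hydroxymethyl)-7-methoxy-2,3-dihydrobenzofuran-5-carboxylate | COC(=O)c1cc(OC)c2c(c1)[C@H](CO)[C@@H](c1ccc(OCc3ccccc3)c(OC)c1)O2
F6 | step 19 | methyl 4-(benzyloxy)-3-methoxy-5-(prop-1-yn-1-yl)benzoate | COC(=O)c1cc(C#CC)c(OCc2ccccc2)c(OC)c1
F7 | step 19 | methyl 4-(benzyloxy)-3-[(1S,2R)-1-(4-benzyloxy-3-methoxyphenyl)-1-hydroxybut-3-en-2-yl]-5-methoxybenzoate | COc1cc([C@@H](O)[C@H](C=C)c2cc(C(=O)OC)cc(OC)c2OCc2ccccc2)ccc1OCc1ccccc1
F8 | step 7 | 6-chloro-3-fluoro-4-methoxypyridazine | COc1cc(Cl)nnc1F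
F9 | step 7 | 6-chloro-3-[(1S,2R)-1-(4-benzyloxy-3-methoxyphenyl)-2-(triisopropylsilyloxymethyl)but-3-ynyloxy]-4-methoxypyridazine | COc1cc(Cl)nnc1O[C@H](c1ccc(OCc2ccccc2)c(OC)c1)[C@@H](CO[Si](C(C)C)(C(C)C)C(C)C)C#C
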